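A leftover opens the question: in the west run, which is the asked flask so far, 22% of the starting material is still free at 20.0 h, yet double product has read 17%, 17% and 16% since 6.00 h.

| flask | starting material | reagent | remark | time |
|---|---|---|---|---|
| west | 0.050 M | 0.045 M | the very flask that is asked about, followed so far |  |
| south-east | 0.034 M | 0.045 M | run made earlier |  |
| flask | 0.050 M | 0.0450 M |  | 20 h |

west run (percent of the starting material charged)

| time / h | double product / % | starting material / % |
|---|---|---|
| 1.50 | 5 | 45 |
| 3.00 | 11 | 36 |
| 6.00 | 17 | 32 |
| 10.0 | 17 | 27 |
| 20.0 | 16 | 22 |

south-east run (percent of the starting material charged)

| time / min | double product / % | starting material / % |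
|---|---|---|
| 8.00 | 1 | 87 |
| 15.0 | 1 | 75 |
| 25.0 | 2 | 69 |
| 50.0 | 1 | 51 |
| 90.0 | 3 | 43 |

(standard deviation of a reading: 1.5 percentage points)

- percent here means starting material units held: one side product counts as two
- double product taken out counts as made
- the earlier runs were read with a standard deviation of 1.5 percentage points
- candidate steps: starting material + reagent -> mono adduct; reagent + mono adduct -> double product; reagent + double product -> tris adduct; double product <-> isomer of the product; starting material <-> dormant form; starting material + mono adduct -> side product
- additions bring no volume worth counting

- larch: at 20 h add reagent, 100% of the amount charged, then wait 10 h
- elm: at 20 h add starting material, 50.0% of the amount charged, then wait 10 h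
- oak: change nothing and wait 10 h more
- alder: at 20 h take out 90% of the double product then present, then wait 10 h

- double product, in percent of the starting material first charged, at 20 h
- what to do for the largest gain in double product; "none" if nothing gains more than 2 percentage points (larch / elm / oak / alder / none)
- double product present, with what was taken out counted in, in percent of the starting material first charged, after larch
- double product present, with what was taken out counted in, in percent of the starting material first charged, after elm

What does the charge allow? In this flask reagent is the limiting reagent, 0.0450 M against 0.050 M of starting material, and at two reagent units per double product the balance stops at 45.0%. But reagent can also turn double product into tris adduct, so how much of that can stand at one time?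

My own reckoning takes the symmetric case as the zero of the scale: every step from starting material to tris adduct equally fast. The number of reagent units on a starting unit is then a Poisson count whose mean is the ladder load, reagent units charged per unit of starting material, here 0.900. The share holding exactly two is load · load · exp(−load) / 2, which gives 16.5%, within the scatter of the last west reading.

Does more reagent help? Larch raises the load to 1.80, and the share to 26.8%, near the symmetric top of 27.1% at load 2. That gain of 10 percentage points exceeds the margin. Elm adds starting material at 20 h, after the west readings of double product have stopped rising, and my ladder counts charges present from the start, so it gives no figure for elm and I expect no gain there. Oak and alder leave the load unchanged. So I commit to larch.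

The forecast gave 16.5% now, larch as the choice, 45% after larch and 16.5% after elm, reasoning that "mono adduct converts over 10 h, adding about 30 units after some tris loss". It shares my choice but stands above my larch figure.

The flask gives 16.1% now, larch with a gain of 6.7 points, 22.7% after larch and 14.0% after elm.

    starting material + reagent → mono adduct (k = 0.00182 L mol⁻¹ s⁻¹)
    reagent + mono adduct → double product (k = 0.00208 L mol⁻¹ s⁻¹)
    reagent + double product → tris adduct (k = 0.00119 L mol⁻¹ s⁻¹)
    double product ⇌ isomer of the product (K = 2.60, k = 4.74 × 10⁻⁶ s⁻¹)
    starting material ⇌ dormant form (K = 0.790, k = 2.25 × 10⁻⁴ s⁻¹)
    starting material + mono adduct → side product (k = 1.36 × 10⁻⁴ L mol⁻¹ s⁻¹)

By the step to tris adduct alone, with the other concentrations as charged, double product has a half-life of 3.6 h, short against 20 h. The load of 1.80 gave 26.8%, and larch stands 4 points lower after 10 h.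

The neighbour flask with 0.020 M of starting material carries a load of 2.25, beyond the top, with a ladder share of 26.7%. Computed, it holds 24.4% double product beside 32.6% tris adduct.

The runs are simulated with constants of no real substance; noise was put on by code.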